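The readings are simulated for an exercise; the scatter is artificial.

Time frames the problem: the earlier runs stop at 20.0 h, while dawn and dusk are read at 4.0 d.

in all of them: electrophile 0.050 M

| charge | nucleophile | solid base | remark | time |
|---|---|---|---|---|
| alpha | 0.060 M | 0.075 M | run made earlier |  |
| epsilon | 0.060 M | 0.10 M | run made earlier |  |
| dawn | 0.0600 M | 0.0500 M |  | 4.0 d |
| dusk | 0.120 M | 0.0500 M |  | 4.0 d |

- alpha (time / h: electrophile / %, target / %): 1.50: 97, 0; 2.50: 94, 4; 4.00: 88, 6; 5.00: 83, 6; 8.00: 73, 7; 12.0: 65, 5; 20.0: 48, 2
- epsilon (time / h: electrophile / %, target / %): 1.00: 96, 1; 3.00: 94, 8; 5.00: 85, 5; 8.00: 78, 5; 12.0: 66, 4; 15.0: 59, 6; 20.0: 46, 7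

(readings scatter by 1.5 percentage points)

- in percentages every species weighs as the electrophile in it: one side product counts as two
- as a solid, counted per litre of solution: solid base
- steps under discussion: solid base <-> free base; acid set free + free base <-> salt of the base; electrophile + target -> side product; nucleophile + acid set free <-> protonated nucleophile; electrophile + nucleophile -> acid set free + target
- at the start none of the solid base is in solution

1. part of the electrophile that has reacted at the end, dawn
2. part of the electrophile that has reacted at the end, dusk
3. what raising the concentration of nucleophile from its lowest to its highest value here does to the part of the electrophile that has reacted (changes below 5 percentage points count as none) (it rises / it falls / no change)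

Write e for the electrophile left, as a fraction of its charge.

1. In alpha and epsilon, solid base differs, 0.075 M against 0.10 M. At 20.0 h electrophile reads 48% and 46%, a gap near the scatter of 1.5 percentage points. The reckoning therefore drops the solid base charge.

2. At that time alpha has lost 52.0% of its electrophile, yet target reads 2%, less. Target is therefore taken as a resting state, so each nucleophile step is reckoned to cost two electrophile.

3. Each step also frees one acid. Nucleophile is dissolved from the start and solid base is not, so nucleophile is taken as the catcher. Two electrophile then cost two nucleophile, one reacted and one protonated.

4. Nucleophile left, per electrophile charged, therefore stays above e by a constant, the spare: nucleophile charge over electrophile charge, minus one. It is 0.200 in dawn and 1.40 in dusk. A positive spare lets e head for zero.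

5. The speed follows: de/dt = −r·e·(e + spare). So ln((e + spare)/e) climbs linearly from its starting value, with slope r·spare. The mean reading 47.0% at 20.0 h gives r = 0.0431 h⁻¹.

6. At 4.0 d this gives 88.5% reacted in dawn and 99.8% in dusk, so the part reacted rises.

7. Step 3 is the weak link. Any acid taken by dissolved base spares nucleophile and raises the dawn figure.

The forecast, reading that target “is eaten by electrophile as fast as it forms”, gave 94% (87% to 99%) for dawn, above this reckoning, 99.6% (97% to 100%) for dusk, and "it rises".

The flask gives 88.6% for dawn and 99.8% for dusk: it rises, by 11 points.

    solid base ⇌ free base, rate k1*(cs1 - [free base]) while solid is left; crystals form when [free base] > cs1 (solubility = 9.00 mM, k = 0.0990 h⁻¹)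
    acid set free + free base ⇌ salt of the base (K = 7.10 × 10⁵ M⁻¹, k = 56.7 M⁻¹ h⁻¹)
    electrophile + target → side product (k = 6.58 M⁻¹ h⁻¹)
    nucleophile + acid set free ⇌ protonated nucleophile, settled at all times (K = 73000 M⁻¹)
    electrophile + nucleophile → acid set free + target (k = 0.437 M⁻¹ h⁻¹)

In dawn at 4.00 d, target's half-life by the side-product step is 0.77 d, shorter than electrophile's 4.4 d by the step with nucleophile. Target stands at 2.29% and side product at 86.3%. Nucleophile left in dawn, per electrophile charged, is 0.303; electrophile left plus the spare is 0.314. A further flask, otherwise like dawn, holds 0.024 M of nucleophile, so its spare is −0.520: nucleophile is the limiting reagent, and the reckoning stops electrophile near 52.0% of its charge. Computed, that flask has 54.0% of its electrophile left at 4.00 d.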